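The route rests on cutting the dihydropyranone ring at C5–C6 and O1–C2: O1–C6 is read as a former aldehyde C=O and C2–C5 as 1-methoxybutadiene. One catalyst-controlled hetero-Diels–Alder reaction then closes the six-membered ring, forms the C5–C6 bond, sets C6 anti to the C2' oxygen and leaves the C3=C4 alkene in place, with C2 at the acetal level, one oxidation from the lactone. The precursor is an open-chain syn,syn-3,5,7-tris(silyloxy)hexadecanal that looks nothing like a lactone; its three stereocentres descend from one catalytic vinylogous aldol (C6') through two boron-chelate syn-reductions.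

Key step: step 7

Numbering: ring atoms O1, C2 (C=O), C3, C4, C5, C6 of the 5,6-dihydro-2H-pyran-2-one; side chain C1' to C15' from the ring. The target is 6S,2'S,4'S,6'S (C6/C2' anti, C2'/C4' syn, C4'/C6' syn). While the hydroxyls are silylated the C2' descriptor reads R through a CIP priority change only; the geometry is unchanged.

Assumption: the senses of induction of (R)-BINOL with Ti(OiPr)4 (step 1) and of the (1S,2R) chromium complex (step 7) are assigned by analogy with simple aldehydes; the mirror-image ligand, equally available, would be used if a model run shows the opposite sense.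

Step 1
Reactants: 1 decanal; 2 1-methoxy-1,3-bis(trimethylsilyloxy)buta-1,3-diene
Product: 4 methyl (5S)-5-hydroxy-3-oxotetradecanoate, via silylated aldol adduct 3 (not isolated)
Conditions: Ti(OiPr)4/(R)-BINOL (1:1, 8 mol%), 4 Å MS, THF, −78 °C to rt; then TFA, −78 °C to rt
Reagents that add atoms: none
Why: Catalytic enantioselective vinylogous Mukaiyama aldol reaction: the BINOLate of tetravalent titanium activates the aldehyde, the terminal CH2 of the bis-silyl dienolate adds to one carbonyl face to set C5 as S (the future C6'), and acid cleaves both silyl groups of adduct 3.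

Step 2
Reactants: 4 methyl (5S)-5-hydroxy-3-oxotetradecanoate
Product: 6 methyl (3S,5S)-3,5-dihydroxytetradecanoate, via boron chelate 5 (not isolated)
Conditions: Et2BOMe (1.1 equiv), THF/MeOH 4:1, −78 °C; NaBH4; AcOH quench, MeOH co-evaporation
Reagents that add atoms: none
Why: Narasaka–Prasad reduction: the C5 borinate chelates the C3 ketone in a half-chair and external hydride adds axially, so the new C3 carbinol (S, the future C4') is set 1,3-syn to C5 by substrate control.

Step 3
Reactants: 6 methyl (3S,5S)-3,5-dihydroxytetradecanoate; 7 tert-butyl acetate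
Product: 8 tert-butyl (5S,7S)-5,7-dihydroxy-3-oxohexadecanoate
Conditions: 7 (5 equiv), LiN(iPr)2 (5 equiv), THF, −78 °C; add 6, −78 to −20 °C; aq. NH4Cl
Reagents that add atoms: none
Why: Crossed Claisen condensation: the non-self-condensing ester enolate, used in excess to absorb the two hydroxyl protons, acylates on the methyl ester (or on the δ-lactone the dialkoxide can form in the flask) and the product stays shielded as its enolate until the quench, with no stereocentre involved.

Step 4
Reactants: 8 tert-butyl (5S,7S)-5,7-dihydroxy-3-oxohexadecanoate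
Product: 10 tert-butyl (3S,5S,7S)-3,5,7-trihydroxyhexadecanoate, via bis-borinate 9 (not isolated)
Conditions: Et2BOMe (2.3 equiv), THF/MeOH 4:1, −78 °C; NaBH4; AcOH quench, MeOH co-evaporation
Reagents that add atoms: none
Why: Second Narasaka–Prasad reduction: excess Et2BOMe borylates both hydroxyls, which keeps 8 in its open keto form, and the C5 borinate–ketone chelate steers axial hydride delivery so that C3 (S, the future C2') is set syn to C5 by relay.

Step 5
Reactants: 10 tert-butyl (3S,5S,7S)-3,5,7-trihydroxyhexadecanoate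
Product: 11 tert-butyl (3S,5S,7S)-3,5,7-tris(tert-butyldimethylsilyloxy)hexadecanoate
Conditions: TBSOTf (3.6 equiv), 2,6-lutidine, CH2Cl2, −78 to 0 °C
Reagents that add atoms: tert-butyldimethylsilyl trifluoromethanesulfonate, CC(C)(C)[Si](C)(C)OS(=O)(=O)C(F)(F)F
Why: Silyl ether formation with a silyl triflate and a hindered base caps all three secondary hydroxyls at low temperature, where the tert-butyl ester is left untouched.

Step 6
Reactants: 11 tert-butyl (3S,5S,7S)-3,5,7-tris(tert-butyldimethylsilyloxy)hexadecanoate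
Product: 12 (3S,5S,7S)-3,5,7-tris(tert-butyldimethylsilyloxy)hexadecanal
Conditions: iBu2AlH (1.2 equiv), CH2Cl2, −78 °C; MeOH, then aq. KNaC4H4O6
Reagents that add atoms: none
Why: Partial ester reduction with a dialkylaluminium hydride: at −78 °C the aluminium hemiacetal is stable and releases the aldehyde only on work-up, and the aldehyde has no epimerisable α-centre.

Step 7
Reactants: 12 (3S,5S,7S)-3,5,7-tris(tert-butyldimethylsilyloxy)hexadecanal; 13 (E)-1-methoxybuta-1,3-diene
Product: 14 (2R,6S)-2-methoxy-6-[(2R,4S,6S)-2,4,6-tris(tert-butyldimethylsilyloxy)pentadecyl]-5,6-dihydro-2H-pyran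
Conditions: 13 (5 equiv), CrCl(C27H29NO2) [tridentate Schiff-base complex of trivalent chromium from (1S,2R)-1-aminoindan-2-ol and 3-(1-adamantyl)-2-hydroxy-5-methylbenzaldehyde] (5 mol%), powdered 4 Å MS, neat or minimal tBuOMe, rt, 24–48 h
Reagents that add atoms: none
Why: The chromium centre binds the aldehyde oxygen and the s-cis diene adds in a concerted, asynchronous endo [4+2] cycloaddition in which the CH2 terminus of the diene bonds to the carbonyl carbon (C5–C6) while the carbonyl oxygen bonds to the methoxy-bearing carbon (O1–C2). The closest known reaction type is the Jacobsen hetero-Diels–Alder reaction of 1-methoxybutadiene with aliphatic aldehydes. The six-membered ring is closed intermolecularly by two new endocyclic bonds formed in one [4+2] event, and the C3=C4 alkene is born in its final position. C6 is set by the catalyst, which shields one carbonyl face to give 6S, and the intrinsic 1,3-anti bias of the β-silyloxy aldehyde points the same way, so catalyst and substrate should be matched; C2 follows from the endo transition state (2,6-cis) and is erased in step 8. The step needs facial selectivity at the aldehyde and regioselectivity, the latter secured by the polarisation of the diene (nucleophilic terminus remote from OMe), and the weak Lewis acidity of the complex should spare the β-silyloxy groups from elimination.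

Step 8
Reactants: 14 (2R,6S)-2-methoxy-6-[(2R,4S,6S)-2,4,6-tris(tert-butyldimethylsilyloxy)pentadecyl]-5,6-dihydro-2H-pyran
Product: 16 (6S)-6-[(2R,4S,6S)-2,4,6-tris(tert-butyldimethylsilyloxy)pentadecyl]-5,6-dihydro-2H-pyran-2-one, via lactol 15 (not isolated)
Conditions: PPTS (cat.), acetone/H2O 10:1, rt; then MnO2, CH2Cl2, rt
Reagents that add atoms: water, O
Why: Mild acid hydrolysis of the allylic methyl acetal gives lactol 15, and MnO2, an oxidant selective for allylic alcohols and lactols, takes it to the α,β-unsaturated δ-lactone without touching the silyl ethers or C6.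

Step 9
Reactants: 16 (6S)-6-[(2R,4S,6S)-2,4,6-tris(tert-butyldimethylsilyloxy)pentadecyl]-5,6-dihydro-2H-pyran-2-one
Product: 17 (6S)-6-[(2S,4S,6S)-2,4,6-trihydroxypentadecyl]-5,6-dihydro-2H-pyran-2-one
Conditions: HF·pyridine, THF/pyridine, 0 °C to rt
Reagents that add atoms: none
Why: Global desilylation with buffered HF under non-basic conditions frees the three hydroxyls while avoiding lactone opening, β-elimination and intramolecular oxa-Michael addition of the C2' hydroxyl.

Compound list
1 | decanal | CCCCCCCCCC=O | starting material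
2 | 1-methoxy-1,3-bis(trimethylsilyloxy)buta-1,3-diene (Chan's diene) | COC(O[Si](C)(C)C)=CC(=C)O[Si](C)(C)C | starting material
3 | methyl (5S)-3,5-bis(trimethylsilyloxy)tetradec-2-enoate, silylated aldol adduct formed in the flask | CCCCCCCCC[C@H](O[Si](C)(C)C)CC(O[Si](C)(C)C)=CC(=O)OC | intermediate
4 | methyl (5S)-5-hydroxy-3-oxotetradecanoate | CCCCCCCCC[C@H](O)CC(=O)CC(=O)OC | intermediate
5 | methyl (5S)-5-[(diethylboranyl)oxy]-3-oxotetradecanoate, boron chelate formed in the flask | CCCCCCCCC[C@H](OB(CC)CC)CC(=O)CC(=O)OC | intermediate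
6 | methyl (3S,5S)-3,5-dihydroxytetradecanoate | CCCCCCCCC[C@H](O)C[C@H](O)CC(=O)OC | intermediate
7 | tert-butyl acetate | CC(=O)OC(C)(C)C | starting material
8 | tert-butyl (5S,7S)-5,7-dihydroxy-3-oxohexadecanoate | CCCCCCCCC[C@H](O)C[C@H](O)CC(=O)CC(=O)OC(C)(C)C | intermediate
9 | tert-butyl (5S,7S)-5,7-bis[(diethylboranyl)oxy]-3-oxohexadecanoate, bis-borinate formed in the flask | CCCCCCCCC[C@H](OB(CC)CC)C[C@H](OB(CC)CC)CC(=O)CC(=O)OC(C)(C)C | intermediate
10 | tert-butyl (3S,5S,7S)-3,5,7-trihydroxyhexadecanoate | CCCCCCCCC[C@H](O)C[C@H](O)C[C@H](O)CC(=O)OC(C)(C)C | intermediate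
11 | tert-butyl (3S,5S,7S)-3,5,7-tris(tert-butyldimethylsilyloxy)hexadecanoate | CCCCCCCCC[C@H](O[Si](C)(C)C(C)(C)C)C[C@H](O[Si](C)(C)C(C)(C)C)C[C@H](O[Si](C)(C)C(C)(C)C)CC(=O)OC(C)(C)C | intermediate
12 | (3S,5S,7S)-3,5,7-tris(tert-butyldimethylsilyloxy)hexadecanal | CCCCCCCCC[C@H](O[Si](C)(C)C(C)(C)C)C[C@H](O[Si](C)(C)C(C)(C)C)C[C@H](O[Si](C)(C)C(C)(C)C)CC=O | intermediate
13 | (E)-1-methoxybuta-1,3-diene | CO/C=C/C=C | starting material
14 | (2R,6S)-2-methoxy-6-[(2R,4S,6S)-2,4,6-tris(tert-butyldimethylsilyloxy)pentadecyl]-5,6-dihydro-2H-pyran (2,6-cis) | CCCCCCCCC[C@H](O[Si](C)(C)C(C)(C)C)C[C@H](O[Si](C)(C)C(C)(C)C)C[C@H](O[Si](C)(C)C(C)(C)C)C[C@@H]1CC=C[C@H](OC)O1 | intermediate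
15 | (6S)-6-[(2R,4S,6S)-2,4,6-tris(tert-butyldimethylsilyloxy)pentadecyl]-5,6-dihydro-2H-pyran-2-ol, lactol formed in the flask as an anomer mixture | CCCCCCCCC[C@H](O[Si](C)(C)C(C)(C)C)C[C@H](O[Si](C)(C)C(C)(C)C)C[C@H](O[Si](C)(C)C(C)(C)C)C[C@@H]1CC=CC(O)O1 | intermediate
16 | (6S)-6-[(2R,4S,6S)-2,4,6-tris(tert-butyldimethylsilyloxy)pentadecyl]-5,6-dihydro-2H-pyran-2-one | CCCCCCCCC[C@H](O[Si](C)(C)C(C)(C)C)C[C@H](O[Si](C)(C)C(C)(C)C)C[C@H](O[Si](C)(C)C(C)(C)C)C[C@@H]1CC=CC(=O)O1 | intermediate
17 | (6S)-6-[(2S,4S,6S)-2,4,6-trihydroxypentadecyl]-5,6-dihydro-2H-pyran-2-one | CCCCCCCCC[C@H](O)C[C@H](O)C[C@H](O)C[C@@H]1CC=CC(=O)O1 | target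

Total step count: 9. Longest linear sequence: 9 steps, from decanal 1.

Steps most likely to fail

1. Step 7. The hindered, heavily silylated aldehyde may add only sluggishly to the weakly nucleophilic mono-oxygenated diene. Facial selectivity may also erode if catalyst and substrate bias prove mismatched, and silanol may be lost by β-elimination on long exposure. The fallback sets out from 12 and keeps the same ring-forming bond but uses a more electron-rich diene and a 1,3-transposition. Cycloaddition of 12 with trans-1-methoxy-3-(trimethylsilyloxy)buta-1,3-diene (COC=CC(=C)O[Si](C)(C)C) under the same chromium complex should give the silyl enol ether cycloadduct F1. Brief TFA treatment then eliminates methanol and the silyl group to give the dihydropyranone F2. Luche reduction (NaBH4, CeCl3·7H2O, MeOH, −78 °C) should deliver the cis allylic alcohol F3. Acid-catalysed Ferrier-type allylic transposition in methanol (PPTS, MeOH) should convert it into the trans methyl acetal F4, the C2 epimer of 14. F4 is hydrolysed under the conditions of step 8, so the fallback comes back to the route at lactol 15.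

2. Step 3. The dialkoxide of the unprotected diol ester is a poor electrophile, so acylation of the enolate may stall, and the β-alkoxide ester may undergo retro-aldol cleavage or dehydration. The fallback sets out from 6 and replaces relay by catalyst control for the third carbinol. Acetonide formation (2,2-dimethoxypropane, PPTS, CH2Cl2) gives the dioxane ester F5. Its Claisen condensation with the lithium enolate of 7 gives the β-keto ester F6. Noyori hydrogenation (H2, RuCl2[(S)-BINAP], MeOH, 50 °C) should set the new carbinol as 3S to give the hydroxy ester F7. Removal of the acetonide (80% aq. AcOH, rt), if it has not already occurred during hydrogenation, comes back to the route at triol ester 10.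

3. Step 4. Closure of the C7 hydroxyl onto the C3 ketone to a six-membered hemiketal may slow the reduction or bypass the boron chelate, which would lower the syn selectivity. The fallback sets out from 8 and again replaces relay by catalyst control: Noyori hydrogenation (H2, RuCl2[(S)-BINAP], MeOH, 50 °C) reduces the β-keto ester through its open form and should give 10 directly, where it rejoins the route. No new compound is made.

Further compounds
F1 | step 7 | (2R,6R)-2-methoxy-4-(trimethylsilyloxy)-6-[(2R,4S,6S)-2,4,6-tris(tert-butyldimethylsilyloxy)pentadecyl]-5,6-dihydro-2H-pyran | CCCCCCCCC[C@H](O[Si](C)(C)C(C)(C)C)C[C@H](O[Si](C)(C)C(C)(C)C)C[C@H](O[Si](C)(C)C(C)(C)C)C[C@@H]1CC(O[Si](C)(C)C)=C[C@H](OC)O1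
F2 | step 7 | (2R)-2-[(2R,4S,6S)-2,4,6-tris(tert-butyldimethylsilyloxy)pentadecyl]-2,3-dihydro-4H-pyran-4-one | CCCCCCCCC[C@H](O[Si](C)(C)C(C)(C)C)C[C@H](O[Si](C)(C)C(C)(C)C)C[C@H](O[Si](C)(C)C(C)(C)C)C[C@@H]1CC(=O)C=CO1
F3 | step 7 | (2S,4S)-2-[(2R,4S,6S)-2,4,6-tris(tert-butyldimethylsilyloxy)pentadecyl]-3,4-dihydro-2H-pyran-4-ol | CCCCCCCCC[C@H](O[Si](C)(C)C(C)(C)C)C[C@H](O[Si](C)(C)C(C)(C)C)C[C@H](O[Si](C)(C)C(C)(C)C)C[C@@H]1C[C@H](O)C=CO1
F4 | step 7 | (2S,6S)-2-methoxy-6-[(2R,4S,6S)-2,4,6-tris(tert-butyldimethylsilyloxy)pentadecyl]-5,6-dihydro-2H-pyran | CCCCCCCCC[C@H](O[Si](C)(C)C(C)(C)C)C[C@H](O[Si](C)(C)C(C)(C)C)C[C@H](O[Si](C)(C)C(C)(C)C)C[C@@H]1CC=C[C@@H](OC)O1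
F5 | step 3 | methyl 2-[(4S,6S)-2,2-dimethyl-6-nonyl-1,3-dioxan-4-yl]acetate | CCCCCCCCC[C@H]1C[C@@H](CC(=O)OC)OC(C)(C)O1
F6 | step 3 | tert-butyl 4-[(4S,6S)-2,2-dimethyl-6-nonyl-1,3-dioxan-4-yl]-3-oxobutanoate | CCCCCCCCC[C@H]1C[C@@H](CC(=O)CC(=O)OC(C)(C)C)OC(C)(C)O1
F7 | step 3 | tert-butyl (3S)-4-[(4R,6S)-2,2-dimethyl-6-nonyl-1,3-dioxan-4-yl]-3-hydroxybutanoate | CCCCCCCCC[C@H]1C[C@@H](C[C@H](O)CC(=O)OC(C)(C)C)OC(C)(C)O1
F0 | step 4 | none | none
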